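**Plan**

Locants: C1 (CH–O-acyl), C2, C3 (C–OH), C4 (CH–iPr), C5, C6, C7 (C–Me), C8, C9=C10 (C10–Me); ring A = C3–C4–C5–C6–C7, ring B = C1–C2–C3–C7–C8–C9–C10.
Enabling feature: C7 is a quaternary ring-fusion carbon next to the C3 carbinol; without the C6–C7 bond it is a methyl-bearing methine whose tertiary C–H lies 1,5 to C6, so ring A can be closed by carbenoid C–H insertion with retention.
Retrosynthetic cuts, in order: ester C1–O(acyl); C1–O (allylic oxidation); C5 carbonyl put back; C6–C7 (C–H insertion, ring A); C5–C6 (acylation of diazomethane); C3–C4 (aldol); C9=C10 (metathesis, ring B); C2–C3 (Grignard acylation); C7–C8 (enolate allylation).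
Forward: acyclic C7 stereocentre, then ring B by metathesis, then the C4/C5 chain added to the C3 ketone, then the diazoketone, then ring A by C6–C7 insertion, then C5 deoxygenation, C1 oxidation and reduction, veratroylation.
Stereochemistry: C7 from an oxazolidinone-directed allylation and kept through the insertion; C3 by enolate attack anti to the C7 methyl; C4 by equilibration next to the C5 ketone; C1 by a reduction directed by the C3 hydroxyl.

Key step: step 8

Remark: compounds 12 to 17 are carried as mixtures of the two C4 epimers. Step 9 rests on the assumption that in ketone 17 the isopropyl group is more stable cis to the C3 oxygen than cis to the C2 methylene.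

Step 1
Reactants: 1 (4R)-4-benzyl-3-propanoyl-1,3-oxazolidin-2-one; 2 3-iodoprop-1-ene
Product: 4 (4R)-4-benzyl-3-[(2S)-2-methylpent-4-enoyl]-1,3-oxazolidin-2-one, via sodium (Z)-enolate 3 (not isolated)
Conditions: NaN(SiMe3)2, THF, −78 °C; then 2, −78 → −40 °C
Reagents that add atoms: none
Why: Evans alkylation, in which the chelated (Z)-enolate is allylated on the face away from the benzyl group, fixing the (S) configuration of the methyl-bearing carbon that becomes C7.

Step 2
Reactants: 4 (4R)-4-benzyl-3-[(2S)-2-methylpent-4-enoyl]-1,3-oxazolidin-2-one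
Product: 5 (2S)-N-methoxy-N,2-dimethylpent-4-enamide
Conditions: MeNH(OMe)·HCl, AlMe3, CH2Cl2, −15 → 0 °C
Reagents that add atoms: N,O-dimethylhydroxylamine hydrochloride, CNOC.Cl
Why: Weinreb amide formation by aluminium amide transamidation at the exocyclic imide carbonyl, which releases the auxiliary under non-basic conditions that should leave the α-stereocentre untouched.

Step 3
Reactants: 5 (2S)-N-methoxy-N,2-dimethylpent-4-enamide; 6 4-bromo-2-methylbut-1-ene
Product: 8 (6S)-2,6-dimethylnona-1,8-dien-5-one, via Grignard reagent 7 (not isolated)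
Conditions: 6, Mg, THF, rt; then 5, THF, 0 °C; 1 M HCl
Reagents that add atoms: none
Why: Weinreb ketone synthesis, in which the Grignard reagent adds once to give a chelated tetrahedral intermediate that collapses to the ketone only on acidic quench, so neither over-addition nor enolisation of the α-methyl centre is expected.

Step 4
Reactants: 8 (6S)-2,6-dimethylnona-1,8-dien-5-one
Product: 9 (2S)-2,5-dimethylcyclohept-4-en-1-one
Conditions: second-generation Grubbs catalyst RuCl2(=CHPh)(PCy3)(H2IMes) (3 mol %), CH2Cl2 (0.01 M), 40 °C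
Reagents that add atoms: none
Why: Ring-closing metathesis of the 1,1-disubstituted and the monosubstituted alkene should close ring B as the trisubstituted cycloheptene with loss of ethene, under neutral conditions that do not affect the α-stereocentre.

Step 5
Reactants: 9 (2S)-2,5-dimethylcyclohept-4-en-1-one; 10 3-methylbutanoic acid
Product: 12 2-[(1R,2S)-1-hydroxy-2,5-dimethylcyclohept-4-en-1-yl]-3-methylbutanoic acid (both C4 epimers), via dilithium enediolate 11 (not isolated)
Conditions: 10, LiN(i-Pr)2 (2.2 equiv), THF, 0 °C → rt; then 9, −78 °C; cold 1 M HCl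
Reagents that add atoms: none
Why: Ivanov-type aldol addition of a carboxylic acid dianion to a ketone, in which attack at C3 anti to the neighbouring C7 methyl should place the new hydroxyl cis to that methyl (substrate control); C4 forms without reliable control and is corrected in step 9, and ketone lost to enolisation stays as its enolate, so the adduct keeps the enantiopurity of 9.

Step 6
Reactants: 12 2-[(1R,2S)-1-hydroxy-2,5-dimethylcyclohept-4-en-1-yl]-3-methylbutanoic acid (both C4 epimers)
Product: 14 2-[(1R,2S)-2,5-dimethyl-1-(triethylsilyloxy)cyclohept-4-en-1-yl]-3-methylbutanoic acid (both C4 epimers), via bis-silyl compound 13 (not isolated)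
Conditions: Et3SiOTf (2.5 equiv), 2,6-lutidine, CH2Cl2, 0 °C → rt; then MeOH–H2O, rt
Reagents that add atoms: triethylsilyl trifluoromethanesulfonate, CC[Si](CC)(CC)OS(=O)(=O)C(F)(F)F
Why: Silylation with a silyl triflate and a hindered pyridine base should cap both the congested tertiary alcohol and the acid, and only the labile silyl ester is hydrolysed in aqueous methanol.

Step 7
Reactants: 14 2-[(1R,2S)-2,5-dimethyl-1-(triethylsilyloxy)cyclohept-4-en-1-yl]-3-methylbutanoic acid (both C4 epimers)
Product: 16 1-diazo-3-[(1R,2S)-2,5-dimethyl-1-(triethylsilyloxy)cyclohept-4-en-1-yl]-4-methylpentan-2-one (both C4 epimers), via acid chloride 15 (not isolated)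
Conditions: 1-chloro-N,N,2-trimethylprop-1-en-1-amine, CH2Cl2, 0 °C → rt; then CH2N2 (excess), Et2O, 0 °C
Reagents that add atoms: diazomethane, C=[N+]=[N-]
Why: Acylation of diazomethane by an acid chloride (first stage of the Arndt–Eistert sequence), the chloride being made under neutral conditions with the chloroenamine so that the tertiary silyl ether survives, while a second equivalent of diazomethane takes up the HCl.

Step 8
Reactants: 16 1-diazo-3-[(1R,2S)-2,5-dimethyl-1-(triethylsilyloxy)cyclohept-4-en-1-yl]-4-methylpentan-2-one (both C4 epimers)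
Product: 17 (3aS,8aS)-6,8a-dimethyl-3-(propan-2-yl)-3a-(triethylsilyloxy)-3,3a,4,5,8,8a-hexahydroazulen-2(1H)-one (both C4 epimers; C4 is C3 of the azulene name)
Conditions: Rh2(OAc)4 (2 mol %), CH2Cl2 (0.01 M), slow addition of 16, rt
Reagents that add atoms: none
Why: Rh2(OAc)4 takes up the diazo carbon C6 with loss of dinitrogen to give an electrophilic rhodium carbenoid, which inserts into the C7–H bond through a concerted three-centre transition state in which hydride transfer and C6–C7 bond formation occur on the same face of C7. The closest known reaction type is the dirhodium-catalysed intramolecular 1,5 C–H insertion of α-diazo ketones into tertiary C–H bonds to give cyclopentanones. Ring A (C3–C4–C5–C6–C7) closes by this 1,5-insertion, C6 bonding to C7 through a six-centre, chair-like array of C6, C5, C4, C3, C7 and the migrating hydrogen. The new quaternary stereocentre C7 is formed with retention, so its configuration is that installed in step 1, and the cis ring fusion follows from the cis relation of the C3 side chain and C7–H set in step 5. The step needs the tertiary C7–H to win over the secondary C2–H bonds (also 1,5), the isopropyl C–H bonds, the ether oxygen and the ring alkene: tertiary C–H bonds are the most reactive towards such carbenoids, the inductive effect of the C3 oxygen weighs equally on C7–H and C2–H, the isopropyl methine would give a four-membered ring and its methyls are primary, the bulky triethylsilyl group shields the oxygen from ylide formation, and cyclopropanation of C9=C10 would require a bridged seven-membered ring.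

Step 9
Reactants: 17 (3aS,8aS)-6,8a-dimethyl-3-(propan-2-yl)-3a-(triethylsilyloxy)-3,3a,4,5,8,8a-hexahydroazulen-2(1H)-one (both C4 epimers)
Product: 18 (3R,3aS,8aS)-6,8a-dimethyl-3-(propan-2-yl)-3a-(triethylsilyloxy)-3,3a,4,5,8,8a-hexahydroazulen-2(1H)-one
Conditions: DBU (0.3 equiv), toluene, rt
Reagents that add atoms: none
Why: Base-mediated epimerisation of the only enolisable stereocentre (C4) through the C4–C5 enolate should converge both epimers on the one with isopropyl cis to the small silyloxy oxygen and trans to the C2 methylene, which is the target configuration; a catalytic non-nucleophilic base at room temperature is chosen to avoid β-elimination of the silanol.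

Step 10
Reactants: 18 (3R,3aS,8aS)-6,8a-dimethyl-3-(propan-2-yl)-3a-(triethylsilyloxy)-3,3a,4,5,8,8a-hexahydroazulen-2(1H)-one
Product: 19 N'-[(3S,3aS,8aS)-6,8a-dimethyl-3-(propan-2-yl)-3a-(triethylsilyloxy)-3,3a,4,5,8,8a-hexahydroazulen-2(1H)-ylidene]-4-methylbenzenesulfonohydrazide
Conditions: TsNHNH2, EtOH, 50 °C
Reagents that add atoms: 4-methylbenzenesulfonohydrazide, Cc1ccc(S(=O)(=O)NN)cc1
Why: Condensation of the cyclopentanone with tosylhydrazide gives the tosylhydrazone; no stereocentre is formed and C4 is already in its stable configuration (the descriptor changes only through ligand priorities).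

Step 11
Reactants: 19 N'-[(3S,3aS,8aS)-6,8a-dimethyl-3-(propan-2-yl)-3a-(triethylsilyloxy)-3,3a,4,5,8,8a-hexahydroazulen-2(1H)-ylidene]-4-methylbenzenesulfonohydrazide
Product: 21 triethyl{[(3R,3aS,8aR)-6,8a-dimethyl-3-(propan-2-yl)-2,3,4,5,8,8a-hexahydroazulen-3a(1H)-yl]oxy}silane, via N-boryl tosylhydrazine 20 (not isolated)
Conditions: catecholborane, CHCl3, 0 °C; then NaOAc·3H2O, reflux
Reagents that add atoms: none
Why: Caglioti-type reductive deoxygenation, in which catecholborane hydroborates the C=N bond and acetate then triggers loss of sulfinate and dinitrogen from the resulting diazene, should leave C5 as a methylene without touching the alkene or the silyl ether.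

Step 12
Reactants: 21 triethyl{[(3R,3aS,8aR)-6,8a-dimethyl-3-(propan-2-yl)-2,3,4,5,8,8a-hexahydroazulen-3a(1H)-yl]oxy}silane
Product: 22 (3R,3aS,8aR)-6,8a-dimethyl-3-(propan-2-yl)-2,3,4,5,8,8a-hexahydroazulen-3a(1H)-ol
Conditions: Bu4NF, THF, rt → 50 °C
Reagents that add atoms: none
Why: Fluoride-induced desilylation frees the tertiary C3 alcohol, and nothing else in the molecule is fluoride-sensitive.

Step 13
Reactants: 22 (3R,3aS,8aR)-6,8a-dimethyl-3-(propan-2-yl)-2,3,4,5,8,8a-hexahydroazulen-3a(1H)-ol
Product: 23 (3R,3aS,8aR)-6,8a-dimethyl-3-(propan-2-yl)-2,3,4,5,8,8a-hexahydroazulene-3a,5(1H)-diol (both C1 epimers; C1 is C5 of the azulene name)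
Conditions: SeO2 (0.5 equiv), t-BuOOH, CH2Cl2, rt
Reagents that add atoms: selenium dioxide, O=[Se]=O (transfers the oxygen); tert-butyl hydroperoxide, CC(C)(C)OO (terminal oxygen source)
Why: Riley allylic oxidation, in which the ene reaction takes place at the more substituted alkene carbon C10 and the ring methylene C1 is normally preferred over the methyl group, the [2,3]-shift returning the double bond to C9=C10; the C1 configuration is not controlled here and is erased in step 14 (any enone 24 formed directly is carried along).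

Step 14
Reactants: 23 (3R,3aS,8aR)-6,8a-dimethyl-3-(propan-2-yl)-2,3,4,5,8,8a-hexahydroazulene-3a,5(1H)-diol (both C1 epimers)
Product: 24 (3R,3aS,8aR)-3a-hydroxy-6,8a-dimethyl-3-(propan-2-yl)-2,3,3a,4,8,8a-hexahydroazulen-5(1H)-one
Conditions: Dess–Martin periodinane, CH2Cl2, rt
Reagents that add atoms: none
Why: Dess–Martin oxidation of the secondary allylic alcohol should give the enone, the tertiary C3 alcohol being inert.

Step 15
Reactants: 24 (3R,3aS,8aR)-3a-hydroxy-6,8a-dimethyl-3-(propan-2-yl)-2,3,3a,4,8,8a-hexahydroazulen-5(1H)-one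
Product: 25 (3R,3aS,5R,8aR)-6,8a-dimethyl-3-(propan-2-yl)-2,3,4,5,8,8a-hexahydroazulene-3a,5(1H)-diol
Conditions: Me4NBH(OAc)3, MeCN–AcOH, −30 °C
Reagents that add atoms: none
Why: Saksena–Evans hydroxyl-directed reduction, in which the C3 hydroxyl exchanges onto boron and delivers hydride to the C1 carbonyl from its own face, should leave the new C1 hydroxyl anti (trans) to the C3 hydroxyl, which is the (R) configuration required.

Step 16
Reactants: 25 (3R,3aS,5R,8aR)-6,8a-dimethyl-3-(propan-2-yl)-2,3,4,5,8,8a-hexahydroazulene-3a,5(1H)-diol; 26 3,4-dimethoxybenzoyl chloride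
Product: 27 (3R,3aS,5R,8aR)-3a-hydroxy-6,8a-dimethyl-3-(propan-2-yl)-1,2,3,3a,4,5,8,8a-octahydroazulen-5-yl 3,4-dimethoxybenzoate
Conditions: 26, Et3N, DMAP (cat.), CH2Cl2, 0 °C → rt
Reagents that add atoms: none
Why: DMAP-catalysed acylation (nucleophilic catalysis) of the secondary allylic alcohol should be selective, because the tertiary ring-fusion alcohol is too hindered to react.

**Compound list**

1 | (4R)-4-benzyl-3-propanoyl-1,3-oxazolidin-2-one | CCC(=O)N1[C@H](Cc2ccccc2)COC1=O | starting material
2 | 3-iodoprop-1-ene | C=CCI | starting material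
3 | sodium (Z)-enolate of 1 | C/C=C(\[O-])N1[C@H](Cc2ccccc2)COC1=O.[Na+] | intermediate
4 | (4R)-4-benzyl-3-[(2S)-2-methylpent-4-enoyl]-1,3-oxazolidin-2-one | C=CC[C@H](C)C(=O)N1[C@H](Cc2ccccc2)COC1=O | intermediate
5 | (2S)-N-methoxy-N,2-dimethylpent-4-enamide | C=CC[C@H](C)C(=O)N(C)OC | intermediate
6 | 4-bromo-2-methylbut-1-ene | C=C(C)CCBr | starting material
7 | (3-methylbut-3-en-1-yl)magnesium bromide | C=C(C)CC[Mg]Br | intermediate
8 | (6S)-2,6-dimethylnona-1,8-dien-5-one | C=CC[C@H](C)C(=O)CCC(C)=C | intermediate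
9 | (2S)-2,5-dimethylcyclohept-4-en-1-one | O=C1CCC(C)=CC[C@@H]1C | intermediate
10 | 3-methylbutanoic acid | CC(C)CC(=O)O | starting material
11 | dilithium 3-methylbut-1-ene-1,1-diolate | CC(C)C=C([O-])[O-].[Li+].[Li+] | intermediate
12 | 2-[(1R,2S)-1-hydroxy-2,5-dimethylcyclohept-4-en-1-yl]-3-methylbutanoic acid, both C4 epimers | CC1=CC[C@H](C)[C@@](O)(C(C(C)C)C(=O)O)CC1 | intermediate
13 | triethylsilyl 2-[(1R,2S)-2,5-dimethyl-1-(triethylsilyloxy)cyclohept-4-en-1-yl]-3-methylbutanoate, both C4 epimers | CC1=CC[C@H](C)[C@@](O[Si](CC)(CC)CC)(C(C(C)C)C(=O)O[Si](CC)(CC)CC)CC1 | intermediate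
14 | 2-[(1R,2S)-2,5-dimethyl-1-(triethylsilyloxy)cyclohept-4-en-1-yl]-3-methylbutanoic acid, both C4 epimers | CC1=CC[C@H](C)[C@@](O[Si](CC)(CC)CC)(C(C(C)C)C(=O)O)CC1 | intermediate
15 | 2-[(1R,2S)-2,5-dimethyl-1-(triethylsilyloxy)cyclohept-4-en-1-yl]-3-methylbutanoyl chloride, both C4 epimers | CC1=CC[C@H](C)[C@@](O[Si](CC)(CC)CC)(C(C(C)C)C(Cl)=O)CC1 | intermediate
16 | 1-diazo-3-[(1R,2S)-2,5-dimethyl-1-(triethylsilyloxy)cyclohept-4-en-1-yl]-4-methylpentan-2-one, both C4 epimers | CC1=CC[C@H](C)[C@@](O[Si](CC)(CC)CC)(C(C(C)C)C(=O)C=[N+]=[N-])CC1 | intermediate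
17 | (3aS,8aS)-6,8a-dimethyl-3-(propan-2-yl)-3a-(triethylsilyloxy)-3,3a,4,5,8,8a-hexahydroazulen-2(1H)-one, both C4 epimers | C1C[C@]2(O[Si](CC)(CC)CC)C(C(C)C)C(=O)C[C@]2(C)CC=C1C | intermediate
18 | (3R,3aS,8aS)-6,8a-dimethyl-3-(propan-2-yl)-3a-(triethylsilyloxy)-3,3a,4,5,8,8a-hexahydroazulen-2(1H)-one | C1C[C@]2(O[Si](CC)(CC)CC)[C@@H](C(C)C)C(=O)C[C@]2(C)CC=C1C | intermediate
19 | N'-[(3S,3aS,8aS)-6,8a-dimethyl-3-(propan-2-yl)-3a-(triethylsilyloxy)-3,3a,4,5,8,8a-hexahydroazulen-2(1H)-ylidene]-4-methylbenzenesulfonohydrazide | C1C[C@]2(O[Si](CC)(CC)CC)[C@@H](C(C)C)C(=NNS(=O)(=O)c3ccc(C)cc3)C[C@]2(C)CC=C1C | intermediate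
20 | N-(1,3,2-benzodioxaborol-2-yl) tosylhydrazine from hydroboration of the C=N bond of 19 | C1C[C@]2(O[Si](CC)(CC)CC)[C@@H](C(C)C)C(N(NS(=O)(=O)c3ccc(C)cc3)B3Oc4ccccc4O3)C[C@]2(C)CC=C1C | intermediate
21 | triethyl{[(3R,3aS,8aR)-6,8a-dimethyl-3-(propan-2-yl)-2,3,4,5,8,8a-hexahydroazulen-3a(1H)-yl]oxy}silane | C1C[C@]2(O[Si](CC)(CC)CC)[C@@H](C(C)C)CC[C@]2(C)CC=C1C | intermediate
22 | (3R,3aS,8aR)-6,8a-dimethyl-3-(propan-2-yl)-2,3,4,5,8,8a-hexahydroazulen-3a(1H)-ol | C1C[C@]2(O)[C@@H](C(C)C)CC[C@]2(C)CC=C1C | intermediate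
23 | (3R,3aS,8aR)-6,8a-dimethyl-3-(propan-2-yl)-2,3,4,5,8,8a-hexahydroazulene-3a,5(1H)-diol, both C1 epimers | OC1C[C@]2(O)[C@@H](C(C)C)CC[C@]2(C)CC=C1C | intermediate
24 | (3R,3aS,8aR)-3a-hydroxy-6,8a-dimethyl-3-(propan-2-yl)-2,3,3a,4,8,8a-hexahydroazulen-5(1H)-one | O=C1C[C@]2(O)[C@@H](C(C)C)CC[C@]2(C)CC=C1C | intermediate
25 | (3R,3aS,5R,8aR)-6,8a-dimethyl-3-(propan-2-yl)-2,3,4,5,8,8a-hexahydroazulene-3a,5(1H)-diol | O[C@@H]1C[C@]2(O)[C@@H](C(C)C)CC[C@]2(C)CC=C1C | intermediate
26 | 3,4-dimethoxybenzoyl chloride | COc1ccc(C(=O)Cl)cc1OC | starting material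
27 | (3R,3aS,5R,8aR)-3a-hydroxy-6,8a-dimethyl-3-(propan-2-yl)-1,2,3,3a,4,5,8,8a-octahydroazulen-5-yl 3,4-dimethoxybenzoate | COc1ccc(C(=O)O[C@@H]2C[C@]3(O)[C@@H](C(C)C)CC[C@]3(C)CC=C2C)cc1OC | target

Total step count: 16. Longest linear sequence: 16 steps (1 to 27).

**Steps most likely to fail**

Step 8. The acceptor-only carbenoid may be diverted, because the C7–H bond is inductively deactivated by the oxygen on C3: insertion into a C2–H bond, attack on the silyl ether oxygen followed by silyl transfer, or carbene dimerisation could compete. The fallback changes the carbenoid to the more selective acceptor/acceptor type. It sets out from acid 14 through its chloride 15 (made as in step 7). Acylation of the lithium enolate of methyl acetate (2 equiv, THF, −78 °C) should give methyl 4-[(1R,2S)-2,5-dimethyl-1-(triethylsilyloxy)cyclohept-4-en-1-yl]-5-methyl-3-oxohexanoate F1. Regitz diazo transfer (4-acetamidobenzenesulfonyl azide, Et3N, MeCN) should give methyl 2-diazo-4-[(1R,2S)-2,5-dimethyl-1-(triethylsilyloxy)cyclohept-4-en-1-yl]-5-methyl-3-oxohexanoate F2. Rh2(OAc)4 in CH2Cl2 should then effect the same C6–C7 insertion to the bicyclic β-keto ester methyl (3aS,8aS)-6,8a-dimethyl-2-oxo-3-(propan-2-yl)-3a-(triethylsilyloxy)-1,2,3,3a,4,5,8,8a-octahydroazulene-1-carboxylate F3. Krapcho dealkoxycarbonylation (LiCl, wet DMSO, 130 °C) removes the ester and the route is rejoined at ketone 17.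

Step 9. The equilibrium may not favour the wanted epimer strongly enough, or the C4–C5 enolate may expel triethylsilanolate (β-elimination) to give the ring-fusion enone. The fallback takes C4 from kinetic control and separation instead of equilibration. With the methyl-bearing C7 acting as the larger ketone substituent, the anti preference typical of α-branched enediolates in step 5 corresponds to the target C4 configuration. The fallback sets out from diazoketone 16, which is stable and not epimerisable under neutral conditions: its C4 epimers are separated by chromatography, and (3R)-1-diazo-3-[(1R,2S)-2,5-dimethyl-1-(triethylsilyloxy)cyclohept-4-en-1-yl]-4-methylpentan-2-one F4 is cyclised alone under the conditions of step 8. This should give the single epimer directly, with no base treatment, and the route is rejoined at 18.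

Step 13. The ene reaction may abstract hydrogen from the C10 methyl group instead of C1 (leading to the primary allylic alcohol or the enal), or the product may be over-oxidised. The fallback brings the oxygen in at C9, where the regiochemistry is unambiguous, and transposes it. It sets out from 22. Hydroboration–oxidation (BH3·THF; then NaOH, H2O2) should give the C9 alcohol with a saturated ring B F5. Dess–Martin oxidation gives the C9 ketone F6. Dehydrogenation with 2-iodoxybenzoic acid (DMSO, 70 °C) can only form the C10=C1 enone F7, because C7 is quaternary. Nucleophilic epoxidation (H2O2, NaOH, MeOH) gives the C1–C10 epoxy C9 ketone F8. Wharton transposition (N2H4·H2O, AcOH, MeOH) returns the C9=C10 alkene with the hydroxyl on C1, and the route is rejoined at 23.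

Further compounds
F1 | step 8 | methyl 4-[(1R,2S)-2,5-dimethyl-1-(triethylsilyloxy)cyclohept-4-en-1-yl]-5-methyl-3-oxohexanoate, both C4 epimers | CC1=CC[C@H](C)[C@@](O[Si](CC)(CC)CC)(C(C(C)C)C(=O)CC(=O)OC)CC1
F2 | step 8 | methyl 2-diazo-4-[(1R,2S)-2,5-dimethyl-1-(triethylsilyloxy)cyclohept-4-en-1-yl]-5-methyl-3-oxohexanoate, both C4 epimers | CC1=CC[C@H](C)[C@@](O[Si](CC)(CC)CC)(C(C(C)C)C(=O)C(=[N+]=[N-])C(=O)OC)CC1
F3 | step 8 | methyl (3aS,8aS)-6,8a-dimethyl-2-oxo-3-(propan-2-yl)-3a-(triethylsilyloxy)-1,2,3,3a,4,5,8,8a-octahydroazulene-1-carboxylate, epimers at C4 and C6 | C1C[C@]2(O[Si](CC)(CC)CC)C(C(C)C)C(=O)C(C(=O)OC)[C@]2(C)CC=C1C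
F4 | step 9 | (3R)-1-diazo-3-[(1R,2S)-2,5-dimethyl-1-(triethylsilyloxy)cyclohept-4-en-1-yl]-4-methylpentan-2-one | CC1=CC[C@H](C)[C@@](O[Si](CC)(CC)CC)([C@@H](C(C)C)C(=O)C=[N+]=[N-])CC1
F5 | step 13 | C9 alcohol of 22 with saturated ring B (C3–OH, C9–OH, C10–H; epimers at C9 and C10) | C1C[C@]2(O)[C@@H](C(C)C)CC[C@]2(C)CC(O)C1C
F6 | step 13 | C9 ketone of 22 with saturated ring B (C3–OH, C9=O; epimers at C10) | C1C[C@]2(O)[C@@H](C(C)C)CC[C@]2(C)CC(=O)C1C
F7 | step 13 | C9 ketone with C10=C1 double bond (C3–OH kept) | C1C[C@]2(O)[C@@H](C(C)C)CC[C@]2(C)CC(=O)C=1C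
F8 | step 13 | C1–C10 epoxide of the C9 ketone (C3–OH kept; epoxide epimers) | C12C[C@]3(O)[C@@H](C(C)C)CC[C@]3(C)CC(=O)C1(C)O2
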